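## The problem

CNP0249049.1 is a 3,4-seco-abietane. A fully substituted benzene ring (ring C) is fused to a single carbocycle, the tetralone ring B (C5–C10); ring A survives only as a propanoic acid arm (C1–C3) on C10 and an isopropenyl group (C4) on C5. Ring C carries six different substituents in fixed order (C8 acyl, C14 hydroxyl, C13 isopropyl, C12 methoxy, C11 hydroxyl, C9 alkyl), so each position must be addressed by a reaction of unambiguous site, and the two phenols need a mask that comes off without touching the methyl ether between them. The two stereocentres are adjacent: the quaternary benzylic C10 (S; methyl, arm, aryl, C5) and the tertiary C5 (S; isopropenyl cis to the C10 methyl). Nothing in the molecule can induce C10, so it must come from reagent control; C5 can be induced by C10, but only by telling a methyl group from the methylene of the arm. The free hydroquinone is oxidised by air, especially in base, the isopropenyl group does not tolerate strong protic acid, and C6 is enolisable; the phenols are therefore unveiled last and harsh acids and oxidants are confined to the arene stage. The enabling feature is the isopropenyl group on C5 beside the C6 methylene that is alpha to the C7 aryl ketone: with a hydroxyl added at C6 this is the product of a carbonyl-ene reaction between a 2-methylpropenyl group on C10 (C5=C4) and a glyoxal aldehyde (C6) on C8, the tether C7–C8–C9–C10 making the new ring six-membered.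

## Retrosynthesis

**31 ⇐ 30 ⇐ 29 (no skeletal bond cut).** Target 31 is traced to the bis(isopropyl ether) acid 30 and then to methyl ester 29. Isopropyl ethers are chosen for O11 and O14 because BCl3 ionises a secondary alkyl aryl ether far more readily than the C12 methyl ether, and because they survive n-BuLi, t-BuLi, boranes and the Lewis acid of the ring closure. The ester is hydrolysed before the phenols are freed, so no hydroquinone meets aqueous base. The forward steps must leave the isopropenyl group alone.

**29 ⇐ 28 (C6–O).** Putting a hydroxyl back on C6 gives α-ketol 28. This costs one later step, because a hydroxyl next to an aryl ketone is removed by SmI2, and its configuration is irrelevant. In return it exposes the ene retron.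

**28 ⇐ 27 (C5–C6, key step).** Cutting C5–C6 with transfer of hydrogen from O6 back to C4 opens ring B to aryl glyoxal 27. The neighbouring cuts (C6–C7 by acylation, C9–C10 by arylation) would close the ring but create neither the isopropenyl group nor C5. The ene cut makes the ring, the isopropenyl group and the C5 stereocentre together. Precursor 27 has one stereocentre and no ring B. The forward reaction must choose the aldehyde over the ketone and ester, and the correct alkene face relative to C10.

**27 ⇐ 26 ⇐ 25 ⇐ 23 ⇐ 21 (functional-group changes).** The glyoxal is made last, by neutral oxidation of primary α-ketol 26. An acetal-masked glyoxal was rejected because its hydrolysis needs acid strong enough to engage the nearby alkene in an uncontrolled cyclisation. The ester arm of 26 is the oxidised form of an allyl group: acid 25 comes from alcohol 23, and 23 from hydroboration of diene 21. In 21 the ketol oxygen is a silyl ether, which falls off in the esterification step. The forward reactions must distinguish a monosubstituted alkene from the trisubstituted one that is kept for the ene step.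

**21 ⇐ 18 + 19 (C7–C8).** The acyl group at C8 comes from aryl bromide 18, through the aryllithium, and the silyloxyacetyl donor 19. The bromide is the only handle compatible with the earlier steps, and the bond must be made before the arm carries an ester, which an aryllithium would attack.

**18 ⇐ 16 + 17 (C4=C5).** The 2-methylpropenyl group comes from aldehyde 16 and the isopropylidene ylide of 17. Aldehyde 16 has no α-hydrogen, so C10 is safe under basic conditions.

**16 ⇐ 14 + 15 (C10–C1).** The quaternary centre is disconnected at the allyl group, giving racemic 2-arylpropanal 14 and allyl alcohol 15. A catalytic asymmetric α-allylation converts both enantiomers of 14 into one enantiomer of 16. This is the only reagent-controlled stereochemical step, and the allyl group already holds the three carbons of the arm.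

**14 ⇐ 13 ⇐ 11 + 12 (C10–C5).** The aldehyde carbon is added to methyl ketone 11 as a methylene from sulfonium salt 12 (oxirane 13) and moved into place by a 1,2-hydride shift. The small sulfur ylide is preferred to a phosphorus ylide because the ketone is flanked on both sides.

**11 ⇐ 8 + 9 (C9–C10).** The acetyl group is placed at C9 of bromoarene 8 by deprotonation between bromine and isopropoxy and acylation with amide 9. The bromine at C8 thus marks C8, directs metalation to C9 and later becomes the C7–C8 bond.

**8 ⇐ 7 ⇐ 6 ⇐ 3 + 4; 3 ⇐ 1 + 2 (arene).** Bromine enters 7 at the position para to the methoxy group. The C13 isopropyl group of 7 comes from carbinol 6, made by directed ortho-metalation of 3 between the methoxy and an isopropoxy group and addition to acetone 4. Ether 3 is the double isopropyl ether formed from 2-methoxyhydroquinone 1 and two equivalents of 2-bromopropane 2, so all three ring oxygens are bought in place.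

## Roads not taken

**Alternative 1:** The aromatic ring itself is disconnected, C8–C14 in the key step and C9–C11 one step earlier, so that the hydroquinone is grown onto a finished ring B. Forward, the 4-hydroxy-4-cyclohexenylcyclobutenone A2 is heated; four-electron ring opening, six-electron ring closure (forming C8–C14) and tautomerisation give hydroquinone A1.
- Merits: the positions of all six arene substituents follow from connectivity alone, and the two phenols appear free beside the methyl ether. On arene regiochemistry this road is better than the chosen plan, which depends on the site of one bromination (step 4).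
- Weak points: both stereocentres must already be present in the cyclohexenyl fragment, so the C5/C10 problem is only moved into an unspecified ring B synthesis. The organometallic must add to the correct carbonyl of an unsymmetrical dione. C7 and C3 arrive as silyl ethers and would have to be oxidised in the presence of an electron-rich free hydroquinone, which would go to the quinone first.
- Comparison: the chosen plan makes both stereocentres itself and reaches the final oxidation levels at C7 and C3 while the phenols are still masked.

**Alternative 2:** Two ring B bonds are cut, C6–C7 and C5–C10. Forward, aldehyde A4, whose arm is tied to O11 as a seven-membered lactone, is irradiated with Ti(OiPr)4; photoenolisation gives a diene that adds across the 2,3-alkene of dienoate A5 to give cycloadduct A3.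
- Merits: ring B, two bonds and both stereocentres come from one convergent step. The relative configuration at C5/C10 is fixed by geometry (the lactone locks the diene terminus and the endo rule places the isopropenyl group), not by a methyl-versus-methylene size difference. On this point, the soft spot of the chosen plan, it is the better design.
- Weak points: the absolute configuration needs a chiral diol ligand on Ti(OiPr)4 acting at a fully substituted diene terminus. The dienophile is an electron-poor diene that can polymerise or isomerise under light. The adduct carries a surplus C6 ester, a C7 alcohol, a second aryl methyl ether to be cleaved selectively and a lactone to be opened.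
- Comparison: the chosen plan takes its absolute configuration from a catalytic reaction known for 2-arylpropanals, delivers C7 as the ketone, and needs one step to remove its single surplus group.

**Alternative 3:** C9–C10 and C1–C2 are cut. Forward, aryl bromide A7, an achiral ketone with two enantiotopic isopropenyl groups on C5, is treated with zerovalent palladium and a chiral bisphosphine. Oxidative addition at C9–Br and 6-exo insertion of one isopropenyl group form C9–C10, the quaternary centre and ring B; the resulting alkylpalladium, which has no β-hydrogen, is coupled with boronate A8 to give tetralone A6.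
- Merits: on paper this is the shortest road. Both stereocentres come from an achiral precursor in one catalytic event, the relative configuration follows from the insertion geometry, the C7 ketone and isopropenyl group are already present, and the acetal ethers come off under mild acid.
- Weak points: oxidative addition must occur at a bromide flanked on both sides on an electron-rich ring, and the insertion must build a quaternary centre next to that ring. Group selection and face selection must both be high, and direct coupling of the arylpalladium with A8 before cyclisation competes. This combination has no close precedent, so the whole route rests on one untested event.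
- Comparison: the chosen plan spreads its risk over steps that each have a direct analogy, at the price of length and of a substrate-controlled ring closure.

Key step: step 15

Remark on step 1: both phenols of 1 are etherified, so the step consumes two molar equivalents of 2; the second equivalent is entered on the reagent line of that step.
Remark on step 8: which enantiomer of the phosphoric acid gives (2R)-16 must be read from a trial run; (S)-TRIP is written, and its antipode serves equally if the sense is opposite.
Remark on reagents: amide 19 and the phosphoric acid are taken as catalogue reagents.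

## Route

Step 1
Reactants: 1 2-methoxybenzene-1,4-diol (2-methoxyhydroquinone); 2 2-bromopropane
Product: 3 1,4-diisopropoxy-2-methoxybenzene
Conditions: 2 (2.5 equiv), K2CO3 (3 equiv), DMF, 60 °C, N2
Reagents that add atoms: 2-bromopropane (second equivalent of 2), CC(C)Br
Why: Twofold Williamson ether synthesis, one molecule of 2 for each phenol; carbonate in DMF suffices for the secondary bromide, and exclusion of air keeps the hydroquinone anion from oxidising.

Step 2
Reactants: 3 1,4-diisopropoxy-2-methoxybenzene; 4 acetone
Product: 6 2-(3,6-diisopropoxy-2-methoxyphenyl)propan-2-ol, via aryllithium 5 (not isolated)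
Conditions: n-BuLi, TMEDA, Et2O, 0 °C → rt; then acetone, −78 °C → rt; H2O
Reagents that add atoms: none
Why: Directed ortho-metalation: the hydrogen between the methoxy and an isopropoxy group is the only one ortho to the better-coordinating methoxy oxygen and is acidified by two flanking oxygens (as in 1,2,4-trimethoxybenzene), so lithiation occurs there and the aryllithium adds to acetone.

Step 3
Reactants: 6 2-(3,6-diisopropoxy-2-methoxyphenyl)propan-2-ol
Product: 7 1,4-diisopropoxy-2-isopropyl-3-methoxybenzene
Conditions: Et3SiH, CF3CO2H, CH2Cl2, 0 °C → rt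
Reagents that add atoms: none
Why: Ionic hydrogenation: trifluoroacetic acid ionises the tertiary benzylic alcohol and triethylsilane transfers hydride to the cation; aryl isopropyl ethers are stable to this acid.

Step 4
Reactants: 7 1,4-diisopropoxy-2-isopropyl-3-methoxybenzene
Product: 8 1-bromo-2,5-diisopropoxy-3-isopropyl-4-methoxybenzene
Conditions: NBS, MeCN, 0 °C
Reagents that add atoms: N-bromosuccinimide, O=C1CCC(=O)N1Br
Why: Electrophilic aromatic bromination; of the two free positions the one para to the methoxy and ortho to an isopropoxy group (C8) is the more activated, as in halogenation and formylation of 1,2,4-trialkoxy-3-alkylbenzenes.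

Step 5
Reactants: 8 1-bromo-2,5-diisopropoxy-3-isopropyl-4-methoxybenzene; 9 N-methoxy-N-methylacetamide
Product: 11 1-(2-bromo-3,6-diisopropoxy-4-isopropyl-5-methoxyphenyl)ethan-1-one, via aryllithium 10 (not isolated)
Conditions: LiN(iPr)2, THF, −78 °C; then 9, −78 → −40 °C; H2O
Reagents that add atoms: none
Why: Deprotonative ortho-lithiation by LiN(iPr)2 at the last ring hydrogen, acidified by the flanking bromine and alkoxy group (cf. 3-bromoanisole), leaves the C–Br bond intact at low temperature, where loss of LiBr to an aryne is also slow; acyl substitution on the N-methoxy-N-methylamide stops at the ketone through the chelated tetrahedral adduct.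

Step 6
Reactants: 11 1-(2-bromo-3,6-diisopropoxy-4-isopropyl-5-methoxyphenyl)ethan-1-one; 12 trimethylsulfonium iodide
Product: 13 2-(2-bromo-3,6-diisopropoxy-4-isopropyl-5-methoxyphenyl)-2-methyloxirane (racemic)
Conditions: KOtBu, DMSO/THF, 0 °C → rt
Reagents that add atoms: none
Why: Corey–Chaykovsky epoxidation: the small dimethylsulfonium methylide adds to a ketone flanked by two ortho substituents, where a phosphorus ylide would be slow, and closes to the oxirane.

Step 7
Reactants: 13 2-(2-bromo-3,6-diisopropoxy-4-isopropyl-5-methoxyphenyl)-2-methyloxirane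
Product: 14 2-(2-bromo-3,6-diisopropoxy-4-isopropyl-5-methoxyphenyl)propanal (racemic)
Conditions: BF3·OEt2 (cat.), CH2Cl2, −78 °C
Reagents that add atoms: none
Why: Meinwald rearrangement: Lewis acid opening to the tertiary benzylic cation and a 1,2-hydride shift from the oxirane CH2; only hydride can migrate, so the 2-arylpropanal is the sole carbonyl product.

Step 8
Reactants: 14 2-(2-bromo-3,6-diisopropoxy-4-isopropyl-5-methoxyphenyl)propanal; 15 allyl alcohol (prop-2-en-1-ol)
Product: 16 (2R)-2-(2-bromo-3,6-diisopropoxy-4-isopropyl-5-methoxyphenyl)-2-methylpent-4-enal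
Conditions: Pd(PPh3)4 (cat.), (S)-TRIP [(S)-3,3′-bis(2,4,6-triisopropylphenyl)-1,1′-binaphthyl-2,2′-diyl hydrogen phosphate] (cat.), Ph2CHNH2 (0.4 equiv), 5 Å MS, toluene, 40 °C; then 1 M HCl
Reagents that add atoms: none
Why: Catalytic asymmetric α-allylation of an α-branched aldehyde (Tsuji–Trost-type alkylation under combined enamine, zerovalent palladium and chiral phosphate catalysis): both enantiomers of 14 pass through the same enamine, which attacks the π-allylpalladium cation paired with the chiral phosphate from one face and creates the quaternary C10. The product has no α-hydrogen and cannot racemise.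

Step 9
Reactants: 16 (2R)-2-(2-bromo-3,6-diisopropoxy-4-isopropyl-5-methoxyphenyl)-2-methylpent-4-enal; 17 isopropyltriphenylphosphonium iodide
Product: 18 1-bromo-2-[(4S)-4,6-dimethylhepta-1,5-dien-4-yl]-3,6-diisopropoxy-5-isopropyl-4-methoxybenzene
Conditions: KN(SiMe3)2, THF, 0 °C; then 16, 0 → 50 °C
Reagents that add atoms: none
Why: Wittig olefination with the non-stabilised isopropylidene ylide; the aldehyde has no α-hydrogen, so it cannot be enolised or epimerised, and an amide base is used so that no alkyllithium meets the aryl bromide.

Step 10
Reactants: 18 1-bromo-2-[(4S)-4,6-dimethylhepta-1,5-dien-4-yl]-3,6-diisopropoxy-5-isopropyl-4-methoxybenzene; 19 2-[(tert-butyldimethylsilyl)oxy]-N-methoxy-N-methylacetamide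
Product: 21 2-[(tert-butyldimethylsilyl)oxy]-1-{2-[(4S)-4,6-dimethylhepta-1,5-dien-4-yl]-3,6-diisopropoxy-5-isopropyl-4-methoxyphenyl}ethan-1-one, via aryllithium 20 (not isolated)
Conditions: t-BuLi (2.1 equiv), THF, −78 °C; then 19, −78 → 0 °C; H2O
Reagents that add atoms: none
Why: Bromine–lithium exchange (two equivalents of t-BuLi) followed by acyl substitution on the N-methoxy-N-methylamide; the chelated adduct releases the ketone only on work-up, and the C7–C8 bond forms at the one position that still carries a handle.

Step 11
Reactants: 21 2-[(tert-butyldimethylsilyl)oxy]-1-{2-[(4S)-4,6-dimethylhepta-1,5-dien-4-yl]-3,6-diisopropoxy-5-isopropyl-4-methoxyphenyl}ethan-1-one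
Product: 23 (4S)-4-(2-{[(tert-butyldimethylsilyl)oxy]acetyl}-3,6-diisopropoxy-4-isopropyl-5-methoxyphenyl)-4,6-dimethylhept-5-en-1-ol, via alkylborane 22 (not isolated)
Conditions: 9-BBN, THF, 0 °C → rt; then H2O2, aq. NaOAc, 0 °C → rt
Reagents that add atoms: hydrogen peroxide, OO
Why: Hydroboration–oxidation: 9-BBN adds anti-Markovnikov to the monosubstituted alkene much faster than to the hindered trisubstituted alkene or the shielded aryl ketone, and buffered peroxide spares the α-silyloxy ketone.

Step 12
Reactants: 23 (4S)-4-(2-{[(tert-butyldimethylsilyl)oxy]acetyl}-3,6-diisopropoxy-4-isopropyl-5-methoxyphenyl)-4,6-dimethylhept-5-en-1-ol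
Product: 25 (4S)-4-(2-{[(tert-butyldimethylsilyl)oxy]acetyl}-3,6-diisopropoxy-4-isopropyl-5-methoxyphenyl)-4,6-dimethylhept-5-enoic acid, via aldehyde 24 (not isolated)
Conditions: TEMPO (2,2,6,6-tetramethylpiperidin-1-oxyl, cat.), PhI(OAc)2, MeCN/H2O, rt
Reagents that add atoms: water, O
Why: Nitroxyl-catalysed oxidation of the primary alcohol through the aldehyde hydrate to the acid; the oxoammonium oxidant does not touch the alkene, the silyl ether or the arene.

Step 13
Reactants: 25 (4S)-4-(2-{[(tert-butyldimethylsilyl)oxy]acetyl}-3,6-diisopropoxy-4-isopropyl-5-methoxyphenyl)-4,6-dimethylhept-5-enoic acid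
Product: 26 methyl (4S)-4-[2-(hydroxyacetyl)-3,6-diisopropoxy-4-isopropyl-5-methoxyphenyl]-4,6-dimethylhept-5-enoate
Conditions: HCl (1.25 M in MeOH), 0 °C → rt
Reagents that add atoms: methanol, CO
Why: Fischer esterification and acid methanolysis of the primary silyl ether in one operation; dilute methanolic HCl at room temperature should leave the aryl isopropyl ethers and the trisubstituted alkene intact.

Step 14
Reactants: 26 methyl (4S)-4-[2-(hydroxyacetyl)-3,6-diisopropoxy-4-isopropyl-5-methoxyphenyl]-4,6-dimethylhept-5-enoate
Product: 27 methyl (4S)-4-[3,6-diisopropoxy-4-isopropyl-5-methoxy-2-(oxoacetyl)phenyl]-4,6-dimethylhept-5-enoate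
Conditions: Dess–Martin periodinane, pyridine, CH2Cl2, 0 °C
Reagents that add atoms: none
Why: Dess–Martin oxidation of the primary α-ketol to the aryl glyoxal under buffered, water-free conditions, so that neither a hydrate nor an acid-induced premature ring closure intervenes; the aldehyde is used at once.

Step 15
Reactants: 27 methyl (4S)-4-[3,6-diisopropoxy-4-isopropyl-5-methoxy-2-(oxoacetyl)phenyl]-4,6-dimethylhept-5-enoate
Product: 28 methyl 3-[(1S,2S)-3-hydroxy-5,8-diisopropoxy-6-isopropyl-7-methoxy-1-methyl-4-oxo-2-(prop-1-en-2-yl)-1,2,3,4-tetrahydronaphthalen-1-yl]propanoate (C3 carbinol as either epimer)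
Conditions: Me2AlCl (2.2 equiv), CH2Cl2, −78 °C; then H2O
Reagents that add atoms: none
Why: Intramolecular carbonyl-ene reaction: Me2AlCl binds the glyoxal aldehyde, C5 of the 2-methylpropenyl group bonds to C6 while a hydrogen of a C4 methyl group passes to the aldehyde oxygen through a six-membered array, and the double bond moves to C4=CH2. The closest known reaction type is the type one intramolecular carbonyl-ene cyclisation of aldehydes and glyoxylates onto trisubstituted alkenes promoted by Me2AlCl or MeAlCl2 (citronellal to isopulegol is the parent case). Ring B closes as a six-membered ring through the tether C7–C8–C9–C10, with the aldehyde oxygen and C4 both left outside the new ring (exo with respect to both π bonds). C10 is carried in unchanged; C5 is set by the alkene face that reaches the aldehyde, which depends on which C10 substituent lies beside the alkene's cis-methyl group: allylic 1,3-strain favours the methyl group there, because the arm could take that place only by turning its second carbon toward the doubly flanked aryl ring, and this puts the isopropenyl group cis to the methyl group (5S). C6 forms as either epimer and is removed in step 16. The step needs chemoselectivity for the aldehyde over the ketone and ester, which its higher electrophilicity and the ring size secure, and it needs the C5 face selectivity, which the low temperature is meant to sharpen; Me2AlCl also scavenges protons, so the alkenes should not isomerise and the isopropyl ethers should stay on.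

Step 16
Reactants: 28 methyl 3-[(1S,2S)-3-hydroxy-5,8-diisopropoxy-6-isopropyl-7-methoxy-1-methyl-4-oxo-2-(prop-1-en-2-yl)-1,2,3,4-tetrahydronaphthalen-1-yl]propanoate
Product: 29 methyl 3-[(1S,2S)-5,8-diisopropoxy-6-isopropyl-7-methoxy-1-methyl-4-oxo-2-(prop-1-en-2-yl)-1,2,3,4-tetrahydronaphthalen-1-yl]propanoate
Conditions: SmI2 (2.5 equiv), THF/MeOH, −78 °C
Reagents that add atoms: none
Why: Samarium diiodide reduction of an α-hydroxy ketone: two single-electron transfers to the aryl ketone expel the C6 hydroxide as the samarium enolate forms, and methanol protonates it at C6. This erases the C6 stereocentre and does not touch C5 or C10.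

Step 17
Reactants: 29 methyl 3-[(1S,2S)-5,8-diisopropoxy-6-isopropyl-7-methoxy-1-methyl-4-oxo-2-(prop-1-en-2-yl)-1,2,3,4-tetrahydronaphthalen-1-yl]propanoate
Product: 30 3-[(1S,2S)-5,8-diisopropoxy-6-isopropyl-7-methoxy-1-methyl-4-oxo-2-(prop-1-en-2-yl)-1,2,3,4-tetrahydronaphthalen-1-yl]propanoic acid
Conditions: LiOH, THF/MeOH/H2O, rt; then dil. HCl
Reagents that add atoms: lithium hydroxide, [Li+].[OH-]
Why: Ester saponification; it is done while the phenols are still masked, because a free hydroquinone would be oxidised in aqueous base.

Step 18
Reactants: 30 3-[(1S,2S)-5,8-diisopropoxy-6-isopropyl-7-methoxy-1-methyl-4-oxo-2-(prop-1-en-2-yl)-1,2,3,4-tetrahydronaphthalen-1-yl]propanoic acid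
Product: 31 3-[(1S,2S)-5,8-dihydroxy-6-isopropyl-7-methoxy-1-methyl-4-oxo-2-(prop-1-en-2-yl)-1,2,3,4-tetrahydronaphthalen-1-yl]propanoic acid (CNP0249049.1)
Conditions: BCl3, CH2Cl2, −78 → 0 °C; then H2O
Reagents that add atoms: none
Why: Lewis acid dealkylation: BCl3 cleaves the two secondary alkyl aryl ethers by ionisation at low temperature, a pathway not open to the C12 methyl ether, and aqueous work-up frees the hydroquinone and the acid.

## Compound list

1 | 2-methoxybenzene-1,4-diol (2-methoxyhydroquinone) | COc1cc(O)ccc1O | starting material
2 | 2-bromopropane | CC(C)Br | starting material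
3 | 1,4-diisopropoxy-2-methoxybenzene | COc1cc(OC(C)C)ccc1OC(C)C | intermediate
4 | acetone | CC(C)=O | starting material
5 | (3,6-diisopropoxy-2-methoxyphenyl)lithium | [Li]c1c(OC)c(OC(C)C)ccc1OC(C)C | intermediate
6 | 2-(3,6-diisopropoxy-2-methoxyphenyl)propan-2-ol | COc1c(OC(C)C)ccc(OC(C)C)c1C(C)(C)O | intermediate
7 | 1,4-diisopropoxy-2-isopropyl-3-methoxybenzene | COc1c(OC(C)C)ccc(OC(C)C)c1C(C)C | intermediate
8 | 1-bromo-2,5-diisopropoxy-3-isopropyl-4-methoxybenzene | COc1c(OC(C)C)cc(Br)c(OC(C)C)c1C(C)C | intermediate
9 | N-methoxy-N-methylacetamide | CC(=O)N(C)OC | starting material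
10 | (2-bromo-3,6-diisopropoxy-4-isopropyl-5-methoxyphenyl)lithium | [Li]c1c(Br)c(OC(C)C)c(C(C)C)c(OC)c1OC(C)C | intermediate
11 | 1-(2-bromo-3,6-diisopropoxy-4-isopropyl-5-methoxyphenyl)ethan-1-one | CC(=O)c1c(Br)c(OC(C)C)c(C(C)C)c(OC)c1OC(C)C | intermediate
12 | trimethylsulfonium iodide | C[S+](C)C.[I-] | starting material
13 | 2-(2-bromo-3,6-diisopropoxy-4-isopropyl-5-methoxyphenyl)-2-methyloxirane (racemic) | CC1(CO1)c1c(Br)c(OC(C)C)c(C(C)C)c(OC)c1OC(C)C | intermediate
14 | 2-(2-bromo-3,6-diisopropoxy-4-isopropyl-5-methoxyphenyl)propanal (racemic) | CC(C=O)c1c(Br)c(OC(C)C)c(C(C)C)c(OC)c1OC(C)C | intermediate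
15 | allyl alcohol (prop-2-en-1-ol) | C=CCO | starting material
16 | (2R)-2-(2-bromo-3,6-diisopropoxy-4-isopropyl-5-methoxyphenyl)-2-methylpent-4-enal | CC(C)Oc1c(OC)c(C(C)C)c(OC(C)C)c(Br)c1[C@@](C)(CC=C)C=O | intermediate
17 | isopropyltriphenylphosphonium iodide | CC(C)[P+](c1ccccc1)(c1ccccc1)c1ccccc1.[I-] | starting material
18 | 1-bromo-2-[(4S)-4,6-dimethylhepta-1,5-dien-4-yl]-3,6-diisopropoxy-5-isopropyl-4-methoxybenzene | CC(C)Oc1c(OC)c(C(C)C)c(OC(C)C)c(Br)c1[C@@](C)(CC=C)C=C(C)C | intermediate
19 | 2-[(tert-butyldimethylsilyl)oxy]-N-methoxy-N-methylacetamide | CON(C)C(=O)CO[Si](C)(C)C(C)(C)C | starting material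
20 | {2-[(4S)-4,6-dimethylhepta-1,5-dien-4-yl]-3,6-diisopropoxy-5-isopropyl-4-methoxyphenyl}lithium | [Li]c1c(OC(C)C)c(C(C)C)c(OC)c(OC(C)C)c1[C@@](C)(CC=C)C=C(C)C | intermediate
21 | 2-[(tert-butyldimethylsilyl)oxy]-1-{2-[(4S)-4,6-dimethylhepta-1,5-dien-4-yl]-3,6-diisopropoxy-5-isopropyl-4-methoxyphenyl}ethan-1-one | CC(C)(C)[Si](C)(C)OCC(=O)c1c(OC(C)C)c(C(C)C)c(OC)c(OC(C)C)c1[C@@](C)(CC=C)C=C(C)C | intermediate
22 | 9-[(4S)-4-(2-{[(tert-butyldimethylsilyl)oxy]acetyl}-3,6-diisopropoxy-4-isopropyl-5-methoxyphenyl)-4,6-dimethylhept-5-en-1-yl]-9-borabicyclo[3.3.1]nonane | CC(C)(C)[Si](C)(C)OCC(=O)c1c(OC(C)C)c(C(C)C)c(OC)c(OC(C)C)c1[C@@](C)(CCCB2C3CCCC2CCC3)C=C(C)C | intermediate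
23 | (4S)-4-(2-{[(tert-butyldimethylsilyl)oxy]acetyl}-3,6-diisopropoxy-4-isopropyl-5-methoxyphenyl)-4,6-dimethylhept-5-en-1-ol | CC(C)(C)[Si](C)(C)OCC(=O)c1c(OC(C)C)c(C(C)C)c(OC)c(OC(C)C)c1[C@@](C)(CCCO)C=C(C)C | intermediate
24 | (4S)-4-(2-{[(tert-butyldimethylsilyl)oxy]acetyl}-3,6-diisopropoxy-4-isopropyl-5-methoxyphenyl)-4,6-dimethylhept-5-enal | CC(C)(C)[Si](C)(C)OCC(=O)c1c(OC(C)C)c(C(C)C)c(OC)c(OC(C)C)c1[C@@](C)(CCC=O)C=C(C)C | intermediate
25 | (4S)-4-(2-{[(tert-butyldimethylsilyl)oxy]acetyl}-3,6-diisopropoxy-4-isopropyl-5-methoxyphenyl)-4,6-dimethylhept-5-enoic acid | CC(C)(C)[Si](C)(C)OCC(=O)c1c(OC(C)C)c(C(C)C)c(OC)c(OC(C)C)c1[C@@](C)(CCC(=O)O)C=C(C)C | intermediate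
26 | methyl (4S)-4-[2-(hydroxyacetyl)-3,6-diisopropoxy-4-isopropyl-5-methoxyphenyl]-4,6-dimethylhept-5-enoate | O=C(CO)c1c(OC(C)C)c(C(C)C)c(OC)c(OC(C)C)c1[C@@](C)(CCC(=O)OC)C=C(C)C | intermediate
27 | methyl (4S)-4-[3,6-diisopropoxy-4-isopropyl-5-methoxy-2-(oxoacetyl)phenyl]-4,6-dimethylhept-5-enoate | O=CC(=O)c1c(OC(C)C)c(C(C)C)c(OC)c(OC(C)C)c1[C@@](C)(CCC(=O)OC)C=C(C)C | intermediate
28 | methyl 3-[(1S,2S)-3-hydroxy-5,8-diisopropoxy-6-isopropyl-7-methoxy-1-methyl-4-oxo-2-(prop-1-en-2-yl)-1,2,3,4-tetrahydronaphthalen-1-yl]propanoate (C3 carbinol as either epimer) | C=C(C)[C@@H]1C(O)C(=O)c2c(OC(C)C)c(C(C)C)c(OC)c(OC(C)C)c2[C@@]1(C)CCC(=O)OC | intermediate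
29 | methyl 3-[(1S,2S)-5,8-diisopropoxy-6-isopropyl-7-methoxy-1-methyl-4-oxo-2-(prop-1-en-2-yl)-1,2,3,4-tetrahydronaphthalen-1-yl]propanoate | C=C(C)[C@@H]1CC(=O)c2c(OC(C)C)c(C(C)C)c(OC)c(OC(C)C)c2[C@@]1(C)CCC(=O)OC | intermediate
30 | 3-[(1S,2S)-5,8-diisopropoxy-6-isopropyl-7-methoxy-1-methyl-4-oxo-2-(prop-1-en-2-yl)-1,2,3,4-tetrahydronaphthalen-1-yl]propanoic acid | C=C(C)[C@@H]1CC(=O)c2c(OC(C)C)c(C(C)C)c(OC)c(OC(C)C)c2[C@@]1(C)CCC(=O)O | intermediate
31 | 3-[(1S,2S)-5,8-dihydroxy-6-isopropyl-7-methoxy-1-methyl-4-oxo-2-(prop-1-en-2-yl)-1,2,3,4-tetrahydronaphthalen-1-yl]propanoic acid (CNP0249049.1) | C=C(C)[C@@H]1CC(=O)c2c(O)c(C(C)C)c(OC)c(O)c2[C@@]1(C)CCC(=O)O | target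

## Step count and least certain steps

Total: 18 steps. Longest linear sequence: 18 steps from 1; every other component is purchased.

**Step 15 (key step).** The most likely failure is poor face selectivity at C5, because the substrate distinguishes only a methyl group from the methylene of the arm beside the alkene's cis-methyl group; an uncatalysed ring closure while 27 is being handled would add to this. The fallback moves stereocontrol from the substrate to a reagent. It sets out from 27 and returns at 28. The 1,2-dicarbonyl unit of 27 is bound in two-point fashion to a chiral Lewis acid, Cu(OTf)2 with one enantiomer of 2,2′-isopropylidenebis(4-tert-butyl-2-oxazoline), which selects the face of the aldehyde carbon C6. Because C5 and C6 are joined in one closed transition state, that choice is passed on to C5; the ligand enantiomer matched with C10 is kept, and C6 is erased in step 16 as before. No new compound arises (entry F0).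

**Step 8.** The most likely failure is slow and poorly selective bond formation, because the enamine carbon carries an aryl group substituted at both ortho positions; insertion of zerovalent palladium into the C–Br bond becomes a side path if the reaction is long. The fallback sets out from 14 and returns at 16. The potassium enolate of 14 is trapped on oxygen with allyl chloroformate to give allyl (1E)-2-(2-bromo-3,6-diisopropoxy-4-isopropyl-5-methoxyphenyl)prop-1-en-1-yl carbonate F1. This enol carbonate then undergoes decarboxylative asymmetric allylic alkylation with Pd2(dba)3 and a C2-symmetric diphosphine ligand built from trans-cyclohexane-1,2-diamine and 2-(diphenylphosphino)benzoic acid. Enolate and allyl cation are released together at the metal, no amine has to condense with the hindered aldehyde, and the enol carbonate geometry defines the prochiral nucleophile.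

**Step 10.** The most likely failure is proton transfer instead of addition: aryllithium 20, flanked by an alkoxy group and the quaternary carbon, may deprotonate amide 19 and return the debrominated arene. The fallback sets out from 18 and returns at 21. The same aryllithium is added to the far more electrophilic (tert-butyldimethylsilyloxy)acetaldehyde to give 2-[(tert-butyldimethylsilyl)oxy]-1-{2-[(4S)-4,6-dimethylhepta-1,5-dien-4-yl]-3,6-diisopropoxy-5-isopropyl-4-methoxyphenyl}ethan-1-ol F2 (both carbinol epimers), which Dess–Martin periodinane oxidises to 21.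

**Step 4.** The most likely failure is bromination at the other free position (C9), alone or in a mixture, since both positions are ortho to an isopropoxy group. The fallback sets out from 7 and returns at 11. The isomeric bromide 1-bromo-2,5-diisopropoxy-4-isopropyl-3-methoxybenzene F3 undergoes bromine–lithium exchange and acylation with 9 to give 1-(2,5-diisopropoxy-4-isopropyl-3-methoxyphenyl)ethan-1-one F4. Its only free ring position is C8, so NBS bromination now has no choice and gives 11. Both regioisomers of the bromination thus converge on 11.

**Step 18.** The most likely failure is loss of the crowded C12 methyl ether, helped by boron held between the new phenol oxygens, or addition of HCl to the isopropenyl group. The fallback sets out from 30 and ends at 31. Oxidative dealkylation with (NH4)2Ce(NO3)6 in aqueous MeCN turns the para-dialkoxyarene into 3-[(1S,2S)-6-isopropyl-7-methoxy-1-methyl-4,5,8-trioxo-2-(prop-1-en-2-yl)-1,2,3,4,5,8-hexahydronaphthalen-1-yl]propanoic acid F5, with the C12 methoxy group kept as a vinylogous ester. Na2S2O4 then reduces the quinone to hydroquinone 31 under neutral conditions.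

## Further compounds

F0 | step 15 | none | none
F1 | step 8 | allyl (1E)-2-(2-bromo-3,6-diisopropoxy-4-isopropyl-5-methoxyphenyl)prop-1-en-1-yl carbonate | C=CCOC(=O)O/C=C(\C)c1c(Br)c(OC(C)C)c(C(C)C)c(OC)c1OC(C)C
F2 | step 10 | 2-[(tert-butyldimethylsilyl)oxy]-1-{2-[(4S)-4,6-dimethylhepta-1,5-dien-4-yl]-3,6-diisopropoxy-5-isopropyl-4-methoxyphenyl}ethan-1-ol (both carbinol epimers) | CC(C)(C)[Si](C)(C)OCC(O)c1c(OC(C)C)c(C(C)C)c(OC)c(OC(C)C)c1[C@@](C)(CC=C)C=C(C)C
F3 | step 4 | 1-bromo-2,5-diisopropoxy-4-isopropyl-3-methoxybenzene | Brc1cc(OC(C)C)c(C(C)C)c(OC)c1OC(C)C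
F4 | step 4 | 1-(2,5-diisopropoxy-4-isopropyl-3-methoxyphenyl)ethan-1-one | CC(=O)c1cc(OC(C)C)c(C(C)C)c(OC)c1OC(C)C
F5 | step 18 | 3-[(1S,2S)-6-isopropyl-7-methoxy-1-methyl-4,5,8-trioxo-2-(prop-1-en-2-yl)-1,2,3,4,5,8-hexahydronaphthalen-1-yl]propanoic acid | C=C(C)[C@@H]1CC(=O)C2=C(C(=O)C(OC)=C(C(C)C)C2=O)[C@@]1(C)CCC(=O)O
A1 | alternative 1 | (5S,6S)-8-[(tert-butyldimethylsilyl)oxy]-5-{3-[(tert-butyldimethylsilyl)oxy]propyl}-2-isopropyl-3-methoxy-5-methyl-6-(prop-1-en-2-yl)-5,6,7,8-tetrahydronaphthalene-1,4-diol | C=C(C)[C@@H]1CC(O[Si](C)(C)C(C)(C)C)c2c(O)c(C(C)C)c(OC)c(O)c2[C@@]1(C)CCCO[Si](C)(C)C(C)(C)C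
A2 | alternative 1 | 4-hydroxy-2-isopropyl-3-methoxy-4-[3-[(tert-butyldimethylsilyl)oxy]-6-{3-[(tert-butyldimethylsilyl)oxy]propyl}-6-methyl-5-(prop-1-en-2-yl)cyclohex-1-en-1-yl]cyclobut-2-en-1-one (ring stereocentres as in A1) | C=C(C)[C@@H]1CC(O[Si](C)(C)C(C)(C)C)C=C([C@@]1(C)CCCO[Si](C)(C)C(C)(C)C)C1(O)C(OC)=C(C(C)C)C1=O
A3 | alternative 2 | tricyclic lactone cycloadduct: ring B with C7 hydroxyl, C6 methoxycarbonyl, C5 isopropenyl and C10 methyl, C12 and C14 methyl ethers, arm closed onto O11 | C=C(C)[C@@H]1[C@@H](C(=O)OC)[C@@H](O)c2c(OC)c(C(C)C)c(OC)c3c2[C@@]1(C)CCC(=O)O3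
A4 | alternative 2 | 8-isopropyl-7,9-dimethoxy-5-methyl-2-oxo-2,3,4,5-tetrahydro-1-benzoxepine-6-carbaldehyde (racemic) | O=Cc1c(OC)c(C(C)C)c(OC)c2OC(=O)CCC(C)c12
A5 | alternative 2 | methyl (2E)-4-methylpenta-2,4-dienoate | C=C(C)/C=C/C(=O)OC
A6 | alternative 3 | (3S,4S)-4-[(2E)-3-ethoxyprop-2-en-1-yl]-7-isopropyl-6-methoxy-5,8-bis(methoxymethoxy)-4-methyl-3-(prop-1-en-2-yl)-3,4-dihydronaphthalen-1(2H)-one | C=C(C)[C@@H]1CC(=O)c2c(OCOC)c(C(C)C)c(OC)c(OCOC)c2[C@@]1(C)C/C=C/OCC
A7 | alternative 3 | 1-[2-bromo-5-isopropyl-4-methoxy-3,6-bis(methoxymethoxy)phenyl]-4-methyl-3-(prop-1-en-2-yl)pent-4-en-1-one | C=C(C)C(CC(=O)c1c(OCOC)c(C(C)C)c(OC)c(OCOC)c1Br)C(C)=C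
A8 | alternative 3 | 2-[(E)-2-ethoxyethenyl]-4,4,5,5-tetramethyl-1,3,2-dioxaborolane | CCO/C=C/B1OC(C)(C)C(C)(C)O1
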